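We have 4 questions, and we answer them by following one molecule through the flask.

1. at 15 d, what has stopped the reaction, if anything has (for what has run out or reacted, a solid counts together with what of it has only dissolved) (all of the solid substrate has reacted / forward and back rates have come level / it is still moving / the partner has run out first)
2. part of the solid substrate that has turned into other species by 15 d (what has only dissolved does not count)
3. the target standing at 15 d, as a percentage of the solid substrate charged
4. the side product standing at 15 d, as a percentage of the solid substrate charged

solid substrate 0.020 M; partner 1.20 equiv (fed, over 15 min); time 15 d

    solid substrate + target → side product (k1 = 32 /M/h)
    dissolved substrate + partner → target (k2 = 1000 /M/h)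
    solid substrate ⇌ dissolved substrate, rate k3*(cs3 - [dissolved substrate]) while solid is left; crystals form when [dissolved substrate] > cs3 (cs3 = 8.7 mM, k3 = 0.086 /h)

- in percentages every species weighs as the solid substrate in it: one side product counts as two
- as a solid, counted per litre of solution: solid substrate
- at the start none of the solid substrate is in solution
- what has only dissolved of solid substrate counts as not reacted
- the reaction counts as stopped when no species that holds the solid substrate changes by six tenths of a point or more over the second half of the time
- run time (flask): 15 d

In the first instants the partner goes in. Once fed, its full charge takes a dissolved molecule at 24.0 /h, far faster than the dissolving coefficient 0.086 /h. So the solid substrate dissolves at its ceiling, 0.748 mM/h, and c(dissolved substrate) sits near 0.0312 mM, far below 8.7 mM. On this reckoning dissolving is the rate-limiting step of target making.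

Now follow a new target molecule. At a fork it either stays or meets solid substrate and becomes side product. At the charged c(solid substrate) its half-life is 1.08 h, shorter than the 13.4 h the solid substrate would last at 1.50 mM/h. So at first c(target) holds a steady state, where making equals eating. As c(solid substrate) falls, c(target) climbs.

On that steady state, target and solid substrate stand equal at 4.84 mM. We call this the meeting concentration, the level at which eating between equal concentrations matches the ceiling rate. The charge of solid substrate does not enter it. There a target molecule lives 6.46 h, longer than the 3.23 h left to the solid substrate, so we take this level as our estimate of the final c(target).

The difference c(solid substrate) minus c(target) falls steadily at 1.50 mM/h. It therefore puts the end of the solid substrate near 16.6 h, well inside the run. By then, on this reckoning, dissolved substrate has drawn 12.4 mM of partner, less than the 24.0 mM charged. We commit to this: the solid substrate runs out first, with conversion 100%, target 24.2% and side product 75.8%.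

The forecast says: all of the solid substrate has reacted, with conversion 100%, target 26% and side product 74%. Its grounds include “Dissolution then runs at its ceiling”. Its target stands above ours.

The simulation gives: all of the solid substrate has reacted, with conversion 100%, target 26.3% and side product 73.7%. At 15.0 d the solid substrate stands at 0%, and 47% of the partner remains.

In this flask the target stands at 5.26 mM, above the meeting concentration 4.84 mM. The neighbouring flask charges 0.080 M of solid substrate, with the equivalents held. The ceiling rate and 32 /M/h stay as they were, so the meeting concentration stays too, and dividing by this charge gives target 6.05%. That neighbouring flask ends with solid substrate at 0%, side product at 93.5% and target at 6.55%, which is 5.24 mM.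

Its constants are invented; the result is computed.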